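The seven-membered ring (C1, C5–C10, daucane numbering) carries its spiro-oxirane at C8 and the cis-diol at C9/C10 on one face, anti to the angular C1 methyl. Together they are the oxidised form of a conjugated 8(14),9-diene. The route therefore closes this ring last, at C9=C10, by ring-closing metathesis of a triene in which a 2-substituted butadiene (arm on C5) meets a neopentyl vinyl group (on C1) across a densely substituted, trans-configured cyclopentane. The cyclopentane comes from a catalytic asymmetric conjugate addition/aldol on 3-methylcyclopentenone. Hydroxyl-directed epoxidation, acylation and osmylation then finish the target without protecting groups.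

Key step: step 6

Remark: the "Why" lines use daucane locants (C1 quaternary ring-fusion carbon with methyl C15; C2, C3; C4 carbinol with isopropyl; C5 ring-fusion CH; C6 acyloxy carbon; C7; C8 spiro carbon with oxirane CH2 C14; C9, C10 carbinol carbons), and the oxirane is treated as a functional group installed on the finished bicyclic carbon skeleton.

Step 1
Reactants: 1 3-methylcyclopent-2-en-1-one; 2 ethynyltrimethylsilane; 3 formaldehyde (monomeric gas from cracked paraformaldehyde)
Product: 6 (2S,3S)-2-(hydroxymethyl)-3-methyl-3-[1-(trimethylsilyl)ethenyl]cyclopentan-1-one, via alkenylalane 4 (not isolated), via aluminium enolate 5 (not isolated)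
Conditions: 2, DIBAL-H, hexanes, 55 °C; then 1, chiral sulfonate-bearing NHC–Ag complex (2.5 mol %), Cu(OTf)2 (5 mol %), THF, −78 °C; then CH2O (g), −78 °C; aq. Rochelle salt
Reagents that add atoms: ethynyltrimethylsilane C#C[Si](C)(C)C; formaldehyde C=O
Why: NHC–Cu-catalysed enantioselective conjugate addition of the α-silylvinylalane (tandem hydroalumination/conjugate addition) builds the quaternary C1 under catalyst control (ligand enantiomer chosen for the S product), and the regiodefined aluminium enolate then undergoes an aldol addition to formaldehyde on the face anti to the bulky silylvinyl group, which sets C5 trans to it.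

Step 2
Reactants: 6 (2S,3S)-2-(hydroxymethyl)-3-methyl-3-[1-(trimethylsilyl)ethenyl]cyclopentan-1-one; 7 isopropylmagnesium chloride
Product: 8 (1R,2S,3S)-2-(hydroxymethyl)-3-methyl-1-(propan-2-yl)-3-[1-(trimethylsilyl)ethenyl]cyclopentan-1-ol
Conditions: i-PrMgCl (3 equiv), LaCl3·2LiCl (1 equiv), THF, −20 → 0 °C
Reagents that add atoms: isopropylmagnesium chloride CC(C)[Mg]Cl
Why: Lanthanide-promoted Grignard 1,2-addition avoids enolisation and retro-aldol of the β-hydroxy ketone, and the isopropyl group enters anti to the adjacent CH2O arm and to the pseudo-axial C1 methyl, so the new tertiary hydroxyl at C4 is cis to the hydroxymethyl group.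

Step 3
Reactants: 8 (1R,2S,3S)-2-(hydroxymethyl)-3-methyl-1-(propan-2-yl)-3-[1-(trimethylsilyl)ethenyl]cyclopentan-1-ol
Product: 9 (1R,2S,3R)-3-ethenyl-2-(hydroxymethyl)-3-methyl-1-(propan-2-yl)cyclopentan-1-ol
Conditions: KOt-Bu (0.3 equiv), 18-crown-6, DMSO–H2O, 70 °C
Reagents that add atoms: none
Why: Base-mediated protodesilylation of the vinylsilane, helped by the neighbouring primary alkoxide (Brook-type 1,5 C→O silyl shift, then hydrolysis of the silyl ether), removes the silicon that served only as a steric control element and touches no stereocentre.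

Step 4
Reactants: 9 (1R,2S,3R)-3-ethenyl-2-(hydroxymethyl)-3-methyl-1-(propan-2-yl)cyclopentan-1-ol
Product: 10 (1R,2R,5R)-2-ethenyl-5-hydroxy-2-methyl-5-(propan-2-yl)cyclopentane-1-carbaldehyde
Conditions: TEMPO (10 mol %), PhI(OAc)2 (1.1 equiv), CH2Cl2, 0 °C → rt
Reagents that add atoms: none
Why: The TEMPO/PhI(OAc)2 oxoammonium oxidation converts only the primary alcohol into the aldehyde under non-basic conditions, the tertiary alcohol and the vinyl group are inert, and C5 already has the thermodynamically preferred configuration (formyl trans to isopropyl and vinyl).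

Step 5
Reactants: 10 (1R,2R,5R)-2-ethenyl-5-hydroxy-2-methyl-5-(propan-2-yl)cyclopentane-1-carbaldehyde; 11 isoprene
Product: 13 (1R,2S,3R)-3-ethenyl-2-[(1S)-1-hydroxy-3-methylidenepent-4-en-1-yl]-3-methyl-1-(propan-2-yl)cyclopentan-1-ol, via isoprenylborane 12 (not isolated)
Conditions: isoprene, KTMP, THF, −78 °C; (−)-Ipc2BOMe; BF3·OEt2; then 10 (reagent in excess, 2.5 equiv), Et2O, −78 °C; NaOH, H2O2
Reagents that add atoms: isoprene C=CC(C)=C
Why: Brown asymmetric isoprenylboration through a closed chair transition state, in which the reagent derived from (+)-α-pinene attacks the Si face of the aldehyde and sets C6 as S by reagent control, the excess reagent compensating for the free tertiary hydroxyl.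

Step 6
Reactants: 13 (1R,2S,3R)-3-ethenyl-2-[(1S)-1-hydroxy-3-methylidenepent-4-en-1-yl]-3-methyl-1-(propan-2-yl)cyclopentan-1-ol
Product: 14 (3R,3aS,4S,8aR)-8a-methyl-6-methylidene-3-(propan-2-yl)-1,2,3,3a,4,5,6,8a-octahydroazulene-3,4-diol
Conditions: Grubbs II (5–10 mol %), CH2Cl2 (0.002 M), 40 °C
Reagents that add atoms: none
Why: Ruthenium-alkylidene olefin metathesis: the catalyst loads onto the unhindered monosubstituted vinyl terminus of the butadiene (C9), the resulting carbene undergoes [2+2]/cycloreversion with the C1 vinyl group, and ethylene is lost. The closest known reaction type is diene–ene ring-closing metathesis giving a cyclic 1,3-diene (ring olefin plus exocyclic methylene). The carbocycle C1–C5–C6–C7–C8–C9–C10 is closed at C9=C10 in a seven-membered RCM mode, the Z geometry being enforced by the ring, across a trans-1,2-disubstituted cyclopentane that gives the trans-fused bicycle. No stereocentre is formed; the four existing ones (C1, C4, C5, C6) are untouched and the free hydroxyls are tolerated by ruthenium. The step needs site selectivity among three olefins (seven-membered ring at C9=C10, not the six-membered ring through C8=C14, and no oligomers): the 1,1-disubstituted C8=C14 bond and the neopentyl C1 vinyl group should not load the catalyst, so the carbene formed at C9 can reach only the C1 vinyl group, and high dilution suppresses cross-metathesis.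

Step 7
Reactants: 14 (3R,3aS,4S,8aR)-8a-methyl-6-methylidene-3-(propan-2-yl)-1,2,3,3a,4,5,6,8a-octahydroazulene-3,4-diol
Product: 15 (3R,3aS,4S,6R,8aR)-8a-methyl-3-(propan-2-yl)-2,3,3a,4,5,8a-hexahydro-1H-spiro[azulene-6,2'-oxirane]-3,4-diol
Conditions: VO(acac)2 (5 mol %), t-BuOOH (1.5 equiv), CH2Cl2, 0 °C
Reagents that add atoms: tert-butyl hydroperoxide CC(C)(C)OO
Why: In this vanadium-catalysed hydroxyl-directed epoxidation the homoallylic 6-OH binds the vanadium peroxide and delivers oxygen to the nearer, exocyclic C8=C14 bond on its own face, which sets C8 with the oxirane oxygen cis to 6-OH.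

Step 8
Reactants: 15 (3R,3aS,4S,6R,8aR)-8a-methyl-3-(propan-2-yl)-2,3,3a,4,5,8a-hexahydro-1H-spiro[azulene-6,2'-oxirane]-3,4-diol; 16 3-methylbutanoic anhydride
Product: 17 (3R,3aS,4S,6R,8aR)-3-hydroxy-8a-methyl-3-(propan-2-yl)-2,3,3a,4,5,8a-hexahydro-1H-spiro[azulene-6,2'-oxiran]-4-yl 3-methylbutanoate
Conditions: (i-BuCO)2O, DMAP (cat.), Et3N, CH2Cl2, 0 °C → rt
Reagents that add atoms: 3-methylbutanoic anhydride CC(C)CC(=O)OC(=O)CC(C)C
Why: DMAP-catalysed acyl transfer esterifies the only secondary hydroxyl (C6), the tertiary C4 hydroxyl being unreactive and the vinyl epoxide stable to the mild base.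

Step 9
Reactants: 17 (3R,3aS,4S,6R,8aR)-3-hydroxy-8a-methyl-3-(propan-2-yl)-2,3,3a,4,5,8a-hexahydro-1H-spiro[azulene-6,2'-oxiran]-4-yl 3-methylbutanoate
Product: 18 (3R,3aS,4S,6S,7S,8S,8aS)-3,7,8-trihydroxy-8a-methyl-3-(propan-2-yl)octahydro-1H-spiro[azulene-6,2'-oxiran]-4-yl 3-methylbutanoate (CNP0307265.1)
Conditions: OsO4 (5 mol %), NMO (2 equiv), acetone–H2O, rt
Reagents that add atoms: osmium tetroxide (catalytic oxygen carrier) O=[Os](=O)(=O)=O; N-methylmorpholine N-oxide C[N+]1([O-])CCOCC1; water O
Why: Upjohn syn-dihydroxylation of the only remaining olefin should take place from the face anti to the axial C1 methyl and the pseudo-axial oxirane CH2 on the two allylic carbons, which places both new hydroxyls (C9, C10) cis to each other, to the oxirane oxygen and to the ester.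

Compound list
1 | 3-methylcyclopent-2-en-1-one | CC1=CC(=O)CC1 | starting material
2 | ethynyltrimethylsilane | C#C[Si](C)(C)C | starting material
3 | formaldehyde (from paraformaldehyde) | C=O | starting material
4 | diisobutyl[1-(trimethylsilyl)ethenyl]alane | C=C([Si](C)(C)C)[Al](CC(C)C)CC(C)C | intermediate
5 | diisobutyl({(3S)-3-methyl-3-[1-(trimethylsilyl)ethenyl]cyclopent-1-en-1-yl}oxy)alane | C=C([Si](C)(C)C)[C@@]1(C)CCC(O[Al](CC(C)C)CC(C)C)=C1 | intermediate
6 | (2S,3S)-2-(hydroxymethyl)-3-methyl-3-[1-(trimethylsilyl)ethenyl]cyclopentan-1-one | C=C([Si](C)(C)C)[C@@]1(C)CCC(=O)[C@@H]1CO | intermediate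
7 | isopropylmagnesium chloride | CC(C)[Mg]Cl | starting material
8 | (1R,2S,3S)-2-(hydroxymethyl)-3-methyl-1-(propan-2-yl)-3-[1-(trimethylsilyl)ethenyl]cyclopentan-1-ol | C=C([Si](C)(C)C)[C@@]1(C)CC[C@@](O)(C(C)C)[C@@H]1CO | intermediate
9 | (1R,2S,3R)-3-ethenyl-2-(hydroxymethyl)-3-methyl-1-(propan-2-yl)cyclopentan-1-ol | C=C[C@@]1(C)CC[C@@](O)(C(C)C)[C@@H]1CO | intermediate
10 | (1R,2R,5R)-2-ethenyl-5-hydroxy-2-methyl-5-(propan-2-yl)cyclopentane-1-carbaldehyde | C=C[C@@]1(C)CC[C@@](O)(C(C)C)[C@@H]1C=O | intermediate
11 | isoprene (2-methylbuta-1,3-diene) | C=CC(C)=C | starting material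
12 | (−)-B-(2-methylidenebut-3-en-1-yl)diisopinocampheylborane (isopinocampheyl groups from (+)-α-pinene) | C=CC(=C)CB([C@H]1[C@H](C)[C@H]2C[C@@H](C1)C2(C)C)[C@H]1[C@H](C)[C@H]2C[C@@H](C1)C2(C)C | intermediate
13 | (1R,2S,3R)-3-ethenyl-2-[(1S)-1-hydroxy-3-methylidenepent-4-en-1-yl]-3-methyl-1-(propan-2-yl)cyclopentan-1-ol | C=C[C@@]1(C)CC[C@@](O)(C(C)C)[C@@H]1[C@@H](O)CC(=C)C=C | intermediate
14 | (3R,3aS,4S,8aR)-8a-methyl-6-methylidene-3-(propan-2-yl)-1,2,3,3a,4,5,6,8a-octahydroazulene-3,4-diol, i.e. (1R,4R,5S,6S)-dauca-8(14),9-diene-4,6-diol | O[C@H]1CC(=C)C=C[C@@]2(C)CC[C@@](O)(C(C)C)[C@H]12 | intermediate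
15 | (3R,3aS,4S,6R,8aR)-8a-methyl-3-(propan-2-yl)-2,3,3a,4,5,8a-hexahydro-1H-spiro[azulene-6,2'-oxirane]-3,4-diol, i.e. (1R,4R,5S,6S,8R)-8,14-epoxydauc-9-ene-4,6-diol | O[C@H]1C[C@]2(CO2)C=C[C@@]3(C)CC[C@@](O)(C(C)C)[C@H]13 | intermediate
16 | 3-methylbutanoic anhydride (isovaleric anhydride) | CC(C)CC(=O)OC(=O)CC(C)C | starting material
17 | (3R,3aS,4S,6R,8aR)-3-hydroxy-8a-methyl-3-(propan-2-yl)-2,3,3a,4,5,8a-hexahydro-1H-spiro[azulene-6,2'-oxiran]-4-yl 3-methylbutanoate | CC(C)CC(=O)O[C@H]1C[C@]2(CO2)C=C[C@@]3(C)CC[C@@](O)(C(C)C)[C@H]13 | intermediate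
18 | (3R,3aS,4S,6S,7S,8S,8aS)-3,7,8-trihydroxy-8a-methyl-3-(propan-2-yl)octahydro-1H-spiro[azulene-6,2'-oxiran]-4-yl 3-methylbutanoate, i.e. (1S,4R,5S,6S,8S,9S,10S)-8,14-epoxy-4,9,10-trihydroxydaucan-6-yl 3-methylbutanoate | CC(C)CC(=O)O[C@H]1C[C@]2(CO2)[C@@H](O)[C@@H](O)[C@@]2(C)CC[C@@](O)(C(C)C)[C@H]12 | target

Total step count: 9
Longest linear sequence: 9 steps (1 → 6 → 8 → 9 → 10 → 13 → 14 → 15 → 17 → 18)

Steps most likely to fail

Step 1 (tandem conjugate addition/aldol). The hindered aluminium enolate may react sluggishly or with poor facial selectivity with gaseous formaldehyde, and the β-hydroxy ketone may lose formaldehyde by retro-aldol on work-up. Fallback: starting again from 1 (with 2), the same conjugate addition is run but the aluminium enolate is silylated (Me3SiOTf) and isolated as the silyl enol ether (S)-trimethyl({3-methyl-3-[1-(trimethylsilyl)ethenyl]cyclopent-1-en-1-yl}oxy)silane F1. This is hydroxymethylated separately in a Lewis-acid Mukaiyama aldol reaction with aqueous formaldehyde (Sc(OTf)3, THF–H2O), again anti to the silylvinyl group, and the sequence returns to the route at 6.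

Step 3 (protodesilylation). The C–Si bond of the hindered α-silylvinyl group may resist the base, or the silyl shift may stall before the carbon–silicon bond is broken. Fallback: from 8, electrophilic ipso-iododesilylation (NIS, MeCN–ClCH2CN, 0 °C) should give the vinyl iodide (1R,2S,3S)-2-(hydroxymethyl)-3-(1-iodoethenyl)-3-methyl-1-(propan-2-yl)cyclopentan-1-ol F2, and palladium-catalysed hydrodeiodination (Pd(PPh3)4, Bu3SnH, THF) then returns to the route at 9.

Step 5 (isoprenylboration). Protonolysis of the allylborane by the free tertiary hydroxyl, retro-aldol of the β-hydroxy aldehyde, or a mismatched reagent/substrate pairing may erode conversion and facial selectivity at C6. Fallback: from 10 (with 11), substrate control replaces reagent control. Metalated isoprene is transmetalated with ZnCl2 to chloro(2-methylidenebut-3-en-1-yl)zinc F3, which first converts the C4 hydroxyl into its zinc alkoxide and then adds to the aldehyde through the alkoxide–zinc–carbonyl chelate from the exposed face (chelation-controlled allylation). A model of this chelate predicts the same 6S configuration, so the fallback returns to the route at 13.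

Further compounds
F1 | step 1 | (S)-trimethyl({3-methyl-3-[1-(trimethylsilyl)ethenyl]cyclopent-1-en-1-yl}oxy)silane | C=C([Si](C)(C)C)[C@@]1(C)CCC(O[Si](C)(C)C)=C1
F2 | step 3 | (1R,2S,3S)-2-(hydroxymethyl)-3-(1-iodoethenyl)-3-methyl-1-(propan-2-yl)cyclopentan-1-ol | C=C(I)[C@@]1(C)CC[C@@](O)(C(C)C)[C@@H]1CO
F3 | step 5 | chloro(2-methylidenebut-3-en-1-yl)zinc | C=CC(=C)C[Zn]Cl
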